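## Retrosynthetic overview

1. The target comes from its ethylene acetal 22 (C6 aldehyde unmasked last). Ring D is closed by a 5-exo vinyl-radical cyclisation (C16 to C13) of propargylic acetate 20, made from aldehyde 16 and acetylide (sets C15).
2. Ring C and the C8/C9 stereocentres come from a Diels–Alder reaction of butadiene with the formyl-activated unsaturated spirolactone 15.
3. Spirolactone 10 comes from enone 4 by C10 formylation (C20), Michael addition to methyl acrylate (C7–C9, sets quaternary C10) and reduction/lactonisation.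
4. Key disconnection C5–C6: enantioselective, desymmetrising addition of a masked formyl radical (an acyl-anion equivalent from 1,3-dioxolane) to the prochiral dienone 2. It creates the C1/C6 1,4-dicarbonyl relationship and the first stereocentre.
5. Ring order: A (from 1), then lactone, then C, then D.

Assumption: atoms carry ent-kaurane numbers throughout (ring A = C1–C5, C10; C6 = aldehyde carbon; C7 = lactone carbonyl; C20 = OCH2; ring C = C8, C9, C11–C14; C15 = carbinol carbon; C16=C17 = exocyclic alkene).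
Assumption: the enantiomer of the amine catalyst of step 2 is taken to be the one that gives (S)-4.

## Route

Step 1
Reactants: 1 4,4-dimethylcyclohex-2-en-1-one
Product: 2 4,4-dimethylcyclohexa-2,5-dien-1-one
Conditions: DDQ (1.3 equiv), TsOH·H2O (cat.), 1,4-dioxane, 100 °C
Reagents that add atoms: none
Why: quinone dehydrogenation of the enone through its dienol (hydride abstraction at C5) gives the symmetric cross-conjugated dienone, which has no stereocentre.

Step 2
Reactants: 2 4,4-dimethylcyclohexa-2,5-dien-1-one; 3 1,3-dioxolane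
Product: 4 (5S)-5-(1,3-dioxolan-2-yl)-4,4-dimethylcyclohex-2-en-1-one
Conditions: (nBu4N)4[W10O32] (2 mol %), the appropriate enantiomer of trans-2-(9H-carbazol-9-yl)cyclohexan-1-amine (20 mol %), PhCO2H (40 mol %), 1,3-dioxolane/MeCN 1:1, 390 nm LEDs, 25 °C, stopped at about 80% conversion
Reagents that add atoms: 1,3-dioxolane, C1COCO1
Why: Proposed new method: the excited decatungstate abstracts the hydridic acetal hydrogen of 1,3-dioxolane to give the nucleophilic 2-dioxolanyl radical (a masked formyl radical, i.e. an acyl-anion equivalent), which adds to C5 of the chiral dienone iminium ion, whose amine shields one of the two enantiotopic faces of the β-carbon so that the dienone is desymmetrised and C5 is set, after which the α-iminyl radical cation is reduced through the carbazole relay and hydrolysed, joining the normally electrophilic C6 and C5 into the C1/C6 1,4-dicarbonyl pattern; the closest known reaction type is iminium-ion trapping of photogenerated acetal radicals (an enantioselective Giese-type radical conjugate addition to cyclic enones).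

Step 3
Reactants: 4 (5S)-5-(1,3-dioxolan-2-yl)-4,4-dimethylcyclohex-2-en-1-one; 5 ethyl formate
Product: 6 (5R)-5-(1,3-dioxolan-2-yl)-6-(hydroxymethylidene)-4,4-dimethylcyclohex-2-en-1-one
Conditions: NaH (1.5 equiv), EtOH (cat.), HCO2Et (5 equiv), THF, 0 °C to rt; AcOH quench
Reagents that add atoms: ethyl formate, CCOC=O
Why: crossed Claisen formylation at C10, the only enolisable position (C4 is quaternary), installs C20 as the enolised aldehyde and leaves C5 untouched.

Step 4
Reactants: 6 (5R)-5-(1,3-dioxolan-2-yl)-6-(hydroxymethylidene)-4,4-dimethylcyclohex-2-en-1-one; 7 methyl acrylate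
Product: 8 methyl 3-[(1S,6R)-6-(1,3-dioxolan-2-yl)-1-formyl-5,5-dimethyl-2-oxocyclohex-3-en-1-yl]propanoate
Conditions: DBU (0.1 equiv), methyl acrylate (1.5 equiv), MeCN, 0 °C to rt
Reagents that add atoms: methyl acrylate, C=CC(=O)OC
Why: Michael addition of the acidic β-keto aldehyde makes quaternary C10, the acrylate entering anti to the neighbouring C5 dioxolanyl group so that C9 is trans and the formyl carbon C20 cis to C6.

Step 5
Reactants: 8 methyl 3-[(1S,6R)-6-(1,3-dioxolan-2-yl)-1-formyl-5,5-dimethyl-2-oxocyclohex-3-en-1-yl]propanoate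
Product: 10 (6S,11R)-11-(1,3-dioxolan-2-yl)-10,10-dimethyl-2-oxaspiro[5.5]undec-8-ene-3,7-dione, via hydroxy ester 9 (not isolated)
Conditions: NaBH4 (0.5 equiv), MeOH/CH2Cl2 1:1, −78 °C; then CSA (0.1 equiv), CH2Cl2, rt
Reagents that add atoms: none
Why: chemoselective borohydride reduction of the aldehyde (much faster than the hindered conjugated ketone or the ester at −78 °C) is followed by acid-catalysed lactonisation onto the methyl ester, helped by the quaternary centre, with no stereocentre touched.

Step 6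
Reactants: 10 (6S,11R)-11-(1,3-dioxolan-2-yl)-10,10-dimethyl-2-oxaspiro[5.5]undec-8-ene-3,7-dione; 5 ethyl formate
Product: 11 (6S,11R)-11-(1,3-dioxolan-2-yl)-4-(hydroxymethylidene)-10,10-dimethyl-2-oxaspiro[5.5]undec-8-ene-3,7-dione
Conditions: LiN(iPr)2 (1.2 equiv), THF, −78 °C, 20 min; HCO2Et (3 equiv), −78 to −20 °C; AcOH quench
Reagents that add atoms: ethyl formate, CCOC=O
Why: Claisen formylation of the lactone enolate at C8, the only acidic C–H (the ring A ketone has no enolisable α- or γ-hydrogen), installs C15 as the enolised formyl group.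

Step 7
Reactants: 11 (6S,11R)-11-(1,3-dioxolan-2-yl)-4-(hydroxymethylidene)-10,10-dimethyl-2-oxaspiro[5.5]undec-8-ene-3,7-dione; 12 buta-1,3-diene
Product: 16 6,6-(ethylenedioxy)-1,15-dioxo-16,17-dinor-6,7-seco-ent-kaura-2,12-dien-7,20-olide, via selenide 13 (not isolated), via selenoxide 14 (not isolated), via formyl enoate 15 (not isolated)
Conditions: PhSeCl (1.1 equiv), pyridine (1.2 equiv), CH2Cl2, 0 °C; 30% aq. H2O2, 0 °C to rt; phase separation and drying; buta-1,3-diene (10 equiv), ZnCl2 (0.2 equiv), CH2Cl2, −20 °C to rt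
Reagents that add atoms: buta-1,3-diene, C=CC=C
Why: selenoxide syn-elimination (β-hydrogens only at C9) gives the doubly activated dienophile 15, and the Diels–Alder reaction with butadiene occurs suprafacially on the face of C8=C9 next to the flat C1 carbonyl and away from the C5 dioxolanyl and C4 methyl groups, which sets C9 and quaternary C8 (lactone cis-fused to ring C, formyl C15 anti to C10) and leaves the C12=C13 alkene.

Step 8
Reactants: 16 6,6-(ethylenedioxy)-1,15-dioxo-16,17-dinor-6,7-seco-ent-kaura-2,12-dien-7,20-olide; 17 ethyne; 18 acetic anhydride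
Product: 20 15-acetoxy-6,6-(ethylenedioxy)-1-oxo-6,7:13,16-diseco-ent-kaura-2,12-dien-16-yn-7,20-olide, via lithium alkoxide 19 (not isolated)
Conditions: ethyne, nBuLi (1.3 equiv), THF/DMPU 5:1, −78 °C; 16, −78 °C, 30 min; Ac2O (3 equiv), −78 to 0 °C
Reagents that add atoms: ethyne, C#C; acetic anhydride, CC(=O)OC(C)=O
Why: non-chelated Felkin–Anh/Cornforth 1,2-addition (C15=O anti to the lactone carbonyl, acetylide anti to the bulky C9 substituent) sets C15 with oxygen on the C9 side, and the alkoxide is acetylated in the flask before it can undergo retro-aldol cleavage.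

Step 9
Reactants: 20 15-acetoxy-6,6-(ethylenedioxy)-1-oxo-6,7:13,16-diseco-ent-kaura-2,12-dien-16-yn-7,20-olide
Product: 22 15-acetoxy-6,6-(ethylenedioxy)-1-oxo-6,7-seco-ent-kaura-2,16-dien-7,20-olide, via vinylstannane 21 (not isolated)
Conditions: Bu3SnH (1.3 equiv, slow addition), Et3B (0.2 equiv), trace air, PhMe, 0 °C to rt; then HCl (1.1 equiv, 2 M in Et2O), CH2Cl2, 0 °C
Reagents that add atoms: none
Why: Stork-type radical cyclisation, in which the stannyl radical adds to the terminal alkyne carbon and the C16 vinyl radical closes 5-exo-trig onto C13 (its configuration fixed by the cis bridge from C8), builds the bicyclo[3.2.1]octane, and protodestannylation then leaves the exocyclic methylene.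

Step 10
Reactants: 22 15-acetoxy-6,6-(ethylenedioxy)-1-oxo-6,7-seco-ent-kaura-2,16-dien-7,20-olide
Product: 23 15-acetoxy-1,6-dioxo-6,7-seco-ent-kaura-2,16-dien-7,20-olide (CNP0108627.4)
Conditions: In(OSO2CF3)3 (5 mol %), acetone/H2O 20:1, rt
Reagents that add atoms: water, O
Why: Lewis-acid-catalysed acetal hydrolysis under nearly neutral conditions frees the C6 aldehyde without ionising the allylic acetate, opening the lactone or epimerising C5.

## Compound list

1 | 4,4-dimethylcyclohex-2-en-1-one | CC1(C)CCC(=O)C=C1 | starting material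
2 | 4,4-dimethylcyclohexa-2,5-dien-1-one | CC1(C)C=CC(=O)C=C1 | intermediate
3 | 1,3-dioxolane | C1COCO1 | starting material
4 | (5S)-5-(1,3-dioxolan-2-yl)-4,4-dimethylcyclohex-2-en-1-one | O=C1C=CC(C)(C)[C@@H](C2OCCO2)C1 | intermediate
5 | ethyl formate | CCOC=O | starting material
6 | (5R)-5-(1,3-dioxolan-2-yl)-6-(hydroxymethylidene)-4,4-dimethylcyclohex-2-en-1-one (enol of the C10-formyl ketone) | O=C1C=CC(C)(C)[C@@H](C2OCCO2)C1=CO | intermediate
7 | methyl acrylate | C=CC(=O)OC | starting material
8 | methyl 3-[(1S,6R)-6-(1,3-dioxolan-2-yl)-1-formyl-5,5-dimethyl-2-oxocyclohex-3-en-1-yl]propanoate (formyl and dioxolanyl cis) | O=C[C@@]1(CCC(=O)OC)C(=O)C=CC(C)(C)[C@H]1C1OCCO1 | intermediate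
9 | methyl 3-[(1S,6R)-6-(1,3-dioxolan-2-yl)-1-(hydroxymethyl)-5,5-dimethyl-2-oxocyclohex-3-en-1-yl]propanoate (hydroxy ester) | OC[C@@]1(CCC(=O)OC)C(=O)C=CC(C)(C)[C@H]1C1OCCO1 | intermediate
10 | (6S,11R)-11-(1,3-dioxolan-2-yl)-10,10-dimethyl-2-oxaspiro[5.5]undec-8-ene-3,7-dione (spirolactone, OCH2 and dioxolanyl cis on ring A) | O=C1CC[C@]2(CO1)C(=O)C=CC(C)(C)[C@H]2C1OCCO1 | intermediate
11 | (6S,11R)-11-(1,3-dioxolan-2-yl)-4-(hydroxymethylidene)-10,10-dimethyl-2-oxaspiro[5.5]undec-8-ene-3,7-dione | O=C1C(=CO)C[C@]2(CO1)C(=O)C=CC(C)(C)[C@H]2C1OCCO1 | intermediate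
12 | buta-1,3-diene | C=CC=C | starting material
13 | selenide: 4-formyl-4-(phenylselanyl) derivative of 10 (both C8 epimers) | O=CC1([Se]c2ccccc2)C[C@]3(COC1=O)C(=O)C=CC(C)(C)[C@H]3C1OCCO1 | intermediate
14 | selenoxide of 13 | O=CC1([Se](=O)c2ccccc2)C[C@]3(COC1=O)C(=O)C=CC(C)(C)[C@H]3C1OCCO1 | intermediate
15 | formyl enoate: (6S,11R)-11-(1,3-dioxolan-2-yl)-10,10-dimethyl-3,7-dioxo-2-oxaspiro[5.5]undeca-4,8-diene-4-carbaldehyde | O=CC1=C[C@]2(COC1=O)C(=O)C=CC(C)(C)[C@H]2C1OCCO1 | intermediate
16 | 6,6-(ethylenedioxy)-1,15-dioxo-16,17-dinor-6,7-seco-ent-kaura-2,12-dien-7,20-olide (lactone cis-fused to ring C; formyl C15 on C8 anti to C10) | O=C[C@]12CC=CC[C@H]1[C@]1(COC2=O)C(=O)C=CC(C)(C)[C@H]1C1OCCO1 | intermediate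
17 | ethyne | C#C | starting material
18 | acetic anhydride | CC(=O)OC(C)=O | starting material
19 | lithium alkoxide of the C15 propargylic alcohol | [Li+].C#C[C@@H]([O-])[C@]12CC=CC[C@H]1[C@]1(COC2=O)C(=O)C=CC(C)(C)[C@H]1C1OCCO1 | intermediate
20 | 15-acetoxy-6,6-(ethylenedioxy)-1-oxo-6,7:13,16-diseco-ent-kaura-2,12-dien-16-yn-7,20-olide (propargylic acetate) | C#C[C@@H](OC(C)=O)[C@]12CC=CC[C@H]1[C@]1(COC2=O)C(=O)C=CC(C)(C)[C@H]1C1OCCO1 | intermediate
21 | vinylstannane: 17-(tributylstannyl) derivative of 22 (E/Z mixture) | CCCC[Sn](CCCC)(CCCC)C=C1[C@@H]2CC[C@@H]3[C@](C2)(C(=O)OC[C@]32C(=O)C=CC(C)(C)[C@H]2C2OCCO2)[C@@H]1OC(C)=O | intermediate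
22 | 15-acetoxy-6,6-(ethylenedioxy)-1-oxo-6,7-seco-ent-kaura-2,16-dien-7,20-olide (ethylene acetal of the target; 15-OAc on the face of ring D away from C14) | C=C1[C@@H]2CC[C@@H]3[C@](C2)(C(=O)OC[C@]32C(=O)C=CC(C)(C)[C@H]2C2OCCO2)[C@@H]1OC(C)=O | intermediate
23 | 15-acetoxy-1,6-dioxo-6,7-seco-ent-kaura-2,16-dien-7,20-olide (CNP0108627.4) | C=C1[C@@H]2CC[C@@H]3[C@](C2)(C(=O)OC[C@]32C(=O)C=CC(C)(C)[C@H]2C=O)[C@@H]1OC(C)=O | target

## Step count and risks

Total step count: 10. Longest linear sequence: 10 steps (from 1).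

The three steps most likely to fail are steps 2, 7 and 8.

Step 2 may give low enantioselectivity, or a second radical addition to the remaining enone. The fallback sets out from 2 and comes back at 4. Dienone 2 is treated with formaldehyde SAMP-hydrazone F1 (a neutral chiral formyl-anion equivalent, made from (S)-1-amino-2-(methoxymethyl)pyrrolidine and paraformaldehyde) and tBuMe2SiOSO2CF3 in CH2Cl2 at −78 °C. This aza-enamine Michael addition gives the silyl dienol ether F2, and Bu4NF work-up gives the keto hydrazone F3. Exchange with ethylene glycol and TsOH in benzene turns the hydrazone into the dioxolane 4 and releases the auxiliary.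

Step 7 may fail through decomposition of the very electrophilic formyl enoate 15 or through poor facial selectivity. The fallback sets out from 10 and comes back at 16. The lithium enolate of 10 is selenenylated (LiN(iPr)2; PhSeBr) to the selenide F4, which is oxidised with H2O2 to the selenoxide F5. This eliminates to the plain unsaturated lactone F6. The Diels–Alder reaction with butadiene is then forced with EtAlCl2 (or 12 kbar) to give the cis-fused adduct F7. C15 is introduced afterwards by aldol reaction of the lithium enolate of F7 with monomeric formaldehyde, on the face anti to C10, to give the hydroxymethyl lactone F8. Dess–Martin oxidation of F8 gives 16.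

Step 8 may give the wrong C15 epimer if lithium chelation competes. The fallback sets out from 16 and comes back at 20. HC≡CMgBr is added without stereocontrol to give the epimeric propargylic alcohols F9, which are oxidised (Dess–Martin periodinane) to the ynone F10. F10 is reduced under chelation control with Zn(BH4)2 in Et2O at −78 °C: zinc bridges the C15 carbonyl and the lactone carbonyl, and hydride enters anti to C9. This gives the single propargylic alcohol F11, which is acetylated (Ac2O, DMAP, pyridine) to 20.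

Further compounds
F1 | step 2 | formaldehyde SAMP-hydrazone, (S)-2-(methoxymethyl)-N-methylidenepyrrolidin-1-amine | C=NN1CCC[C@H]1COC
F2 | step 2 | silyl dienol ether of the hydrazone adduct (C1 OSiMe2tBu, C1=C10, C2=C3) | CC(C)(C)[Si](C)(C)OC1=C[C@H](C=NN2CCC[C@H]2COC)C(C)(C)C=C1
F3 | step 2 | keto hydrazone, SAMP-hydrazone of (1S)-6,6-dimethyl-4-oxocyclohex-2-ene-1-carbaldehyde | O=C1C=CC(C)(C)[C@@H](C=NN2CCC[C@H]2COC)C1
F4 | step 7 | 4-(phenylselanyl) derivative of 10 (C8 epimers) | O=C1C([Se]c2ccccc2)C[C@]3(CO1)C(=O)C=CC(C)(C)[C@H]3C1OCCO1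
F5 | step 7 | selenoxide of F4 | O=C1C([Se](=O)c2ccccc2)C[C@]3(CO1)C(=O)C=CC(C)(C)[C@H]3C1OCCO1
F6 | step 7 | (6S,11R)-11-(1,3-dioxolan-2-yl)-10,10-dimethyl-2-oxaspiro[5.5]undeca-4,8-diene-3,7-dione | O=C1C=C[C@]2(CO1)C(=O)C=CC(C)(C)[C@H]2C1OCCO1
F7 | step 7 | 6,6-(ethylenedioxy)-1-oxo-15,16,17-trinor-6,7-seco-ent-kaura-2,12-dien-7,20-olide (cis-fused, H at C8) | [C@H]12CC=CC[C@H]1[C@]1(COC2=O)C(=O)C=CC(C)(C)[C@H]1C1OCCO1
F8 | step 7 | 15-hydroxy analogue of 16 (CH2OH on C8 anti to C10) | OC[C@]12CC=CC[C@H]1[C@]1(COC2=O)C(=O)C=CC(C)(C)[C@H]1C1OCCO1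
F9 | step 8 | C15-epimeric propargylic alcohols from 16 | C#CC(O)[C@]12CC=CC[C@H]1[C@]1(COC2=O)C(=O)C=CC(C)(C)[C@H]1C1OCCO1
F10 | step 8 | C15 ynone | C#CC(=O)[C@]12CC=CC[C@H]1[C@]1(COC2=O)C(=O)C=CC(C)(C)[C@H]1C1OCCO1
F11 | step 8 | propargylic alcohol with the C15 configuration of 20 | C#C[C@@H](O)[C@]12CC=CC[C@H]1[C@]1(COC2=O)C(=O)C=CC(C)(C)[C@H]1C1OCCO1
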